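**Plan**
Retrosynthetic cuts, in order: the four aryl O–CH3 bonds; in ring C the lactone O1–C2 bond and the C5–C6 bond; the bond from the benzylic CH2 to C6 of ring C; in ring B the C1'–C6' bond; last, the bond from the diaryl ketone carbon to C1'.
Enabling feature: in ring B, C1' carries the diaryl ketone, C2' and C4' carry OH and C6' carries the CH2 group. The ring is therefore the aldol-folded form of ArC(=O)–C1'H2–C2'(=O)–C3'H2–C4'(=O)–C5'H2–C6'(=O)–CH3, and that chain minus one water is a 2,6-disubstituted 4-pyranone.
Forward, first half: ring A is bought as 5-propylresorcinol and turned into an aldehyde. Lithiated 2,6-dimethyl-4-pyranone is added, the carbinol is oxidised, and hydroxide unmasks the tetraketone so that ring B closes.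
Forward, second half: the C6' methyl group is carboxylated, the acid is extended with a dioxinone, ring C closes by acylketene lactonisation, and BBr3 frees the four phenols.
Stereochemistry: the target has no stereocentre. The single carbinol centre met on the way is racemic and is removed by oxidation.

Key step: step 5

Assumption: the target is handled as the 4-hydroxy-2-pyranone tautomer drawn, primed locants refer to ring B as defined above, and the lithium amide bases are used as bought reagents.

**Step 1**
Reactants: 1 5-propylbenzene-1,3-diol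
Product: 2 1,3-dimethoxy-5-propylbenzene
Conditions: MeI, K2CO3, acetone, reflux
Reagents that add atoms: iodomethane, CI
Why: Williamson O-alkylation of both phenoxides gives ethers that survive hydroxide, lithium amides and heat and fall only to BBr3 in the last step.

**Step 2**
Reactants: 2 1,3-dimethoxy-5-propylbenzene
Product: 4 2,4-dimethoxy-6-propylbenzaldehyde, via aryl iminium salt 3 (not isolated)
Conditions: POCl3, DMF, 0 °C → 70 °C; then aq. NaOH
Reagents that add atoms: N,N-dimethylformamide, CN(C)C=O; water, O; phosphoryl chloride, O=P(Cl)(Cl)Cl (counter-ion of 3 only)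
Why: Vilsmeier–Haack formylation should go to C4 of 2, para to one methoxy group and ortho to the other, rather than to the crowded C2 between the two methoxy groups, as is usual for 5-alkylresorcinol dimethyl ethers.

**Step 3**
Reactants: 5 2,6-dimethyl-4H-pyran-4-one; 4 2,4-dimethoxy-6-propylbenzaldehyde
Product: 7 (±)-2-[2-(2,4-dimethoxy-6-propylphenyl)-2-hydroxyethyl]-6-methyl-4H-pyran-4-one, via lithiated pyranone 6 (not isolated)
Conditions: 5, LiN(SiMe3)2, THF, −78 °C; then 4, −78 °C; AcOH quench
Reagents that add atoms: lithium bis(trimethylsilyl)amide, [Li+].C[Si](C)(C)[N-][Si](C)(C)C (lithium of 6 only)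
Why: Lateral (vinylogous) deprotonation of a 4-pyranone methyl group gives dienolate 6, which adds 1,2 to the aldehyde; using the aldehyde instead of a 2,6-disubstituted aroyl chloride avoids O-acylation, double acylation and quenching of 6 by an acidic product, and the new carbinol centre forms racemic and is erased in step 4.

**Step 4**
Reactants: 7 (±)-2-[2-(2,4-dimethoxy-6-propylphenyl)-2-hydroxyethyl]-6-methyl-4H-pyran-4-one
Product: 8 2-[2-(2,4-dimethoxy-6-propylphenyl)-2-oxoethyl]-6-methyl-4H-pyran-4-one
Conditions: Dess–Martin periodinane, NaHCO3, CH2Cl2, 0 °C → rt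
Reagents that add atoms: none
Why: Dess–Martin oxidation of a secondary benzylic alcohol under buffered conditions should keep the electron-rich carbinol from dehydrating to the styrylpyranone.

**Step 5**
Reactants: 8 2-[2-(2,4-dimethoxy-6-propylphenyl)-2-oxoethyl]-6-methyl-4H-pyran-4-one
Product: 10 (2,4-dihydroxy-6-methylphenyl)(2,4-dimethoxy-6-propylphenyl)methanone, via open-chain tetraketone 9 (not isolated)
Conditions: 2 M aq. KOH, 1,4-dioxane, 60 °C, Ar; then 2 M HCl, 0 °C
Reagents that add atoms: water, O
Why: Hydroxide adds in conjugate fashion to an oxygen-bearing ring carbon of the 4-pyranone (C6 or C2, both leading to the same chain), and β-elimination of the ring oxygen sets free tetraketone 9 as its polyenolate. The C1' methylene of 9, acidified by the aryl ketone and by the C2' carbonyl, then attacks the terminal acetyl carbonyl, which forms the C1'–C6' bond and closes ring B in a 6-(enolexo)-exo-trig aldol addition; loss of water and enolisation of the C2' and C4' carbonyl groups make the ring aromatic and the sequence irreversible. The closest known reaction type is the base-induced biomimetic cyclisation of 1,3,5,7-tetracarbonyl chains, free or masked as 4-pyranones, to 2,4-dihydroxy-6-alkylphenyl ketones. No stereocentre results, since the transient aldol carbinol carbon ends as aromatic C6'. The step needs one aldol fold out of three six-membered ones: attack of C5' on the aryl ketone is shut off because that carbonyl lies between an ortho methoxy and an ortho propyl group and is fed by two methoxy donors, and attack of the terminal CH3 on the C2' carbonyl would pair the least acidic carbon with a carbonyl held as the enolate of the most acidic 1,3-diketone unit. Exclusion of air and a moderate temperature should hold back retro-Claisen cleavage and oxidation of the electron-rich product.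

**Step 6**
Reactants: 10 (2,4-dihydroxy-6-methylphenyl)(2,4-dimethoxy-6-propylphenyl)methanone
Product: 11 (2,4-dimethoxy-6-methylphenyl)(2,4-dimethoxy-6-propylphenyl)methanone
Conditions: MeI (excess), K2CO3, DMF, 40 °C
Reagents that add atoms: iodomethane, CI
Why: Williamson methylation in warm DMF should also alkylate the C2' hydroxyl that is hydrogen-bonded to the ketone, and removing both acidic protons is a precondition for the carbanion chemistry of step 7.

**Step 7**
Reactants: 11 (2,4-dimethoxy-6-methylphenyl)(2,4-dimethoxy-6-propylphenyl)methanone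
Product: 13 [2-(2,4-dimethoxy-6-propylbenzoyl)-3,5-dimethoxyphenyl]acetic acid, via lithium dienolate 12 (not isolated)
Conditions: lithium 2,2,6,6-tetramethylpiperidide, THF, −78 °C; CO2 (g), −78 → 0 °C; then 1 M HCl
Reagents that add atoms: carbon dioxide, O=C=O; lithium 2,2,6,6-tetramethylpiperidide, [Li+].CC1(C)CCCC(C)(C)[N-]1 (lithium of 12 only)
Why: This is a lateral lithiation of an ortho-toluoyl carbonyl compound, in which an amide base that has no β-hydrogen to deliver as hydride and cannot add to the shielded ketone removes a proton from the C6' methyl group (the primary CH3 should react ahead of the propyl benzylic CH2, whose dienolate would suffer allylic strain), and dienolate 12 is carboxylated at carbon by CO2.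

**Step 8**
Reactants: 13 [2-(2,4-dimethoxy-6-propylbenzoyl)-3,5-dimethoxyphenyl]acetic acid; 14 2,2,6-trimethyl-4H-1,3-dioxin-4-one
Product: 17 6-{3-[2-(2,4-dimethoxy-6-propylbenzoyl)-3,5-dimethoxyphenyl]-2-oxopropyl}-2,2-dimethyl-4H-1,3-dioxin-4-one, via acyl imidazolide 15 (not isolated), via dioxinone lithium dienolate 16 (not isolated)
Conditions: 13, 1,1'-carbonyldiimidazole, THF, rt; separately 14 (3 equiv), LiN(SiMe3)2, THF, −78 °C; solutions combined, −78 → −20 °C; then 1 M HCl, 0 °C
Reagents that add atoms: 1,1'-carbonyldiimidazole, O=C(n1ccnc1)n1ccnc1 (imidazolyl group of 15 only); lithium bis(trimethylsilyl)amide, [Li+].C[Si](C)(C)[N-][Si](C)(C)C (lithium of 16 only)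
Why: Vinylogous Claisen-type C-acylation at the γ-carbon of dioxinone dienolate 16 by acyl imidazolide 15 is a standard entry to 6-(2-oxoalkyl)dioxinones, the excess of 16 takes up the imidazole proton and the acidic product, and the tetra-ortho-substituted diaryl ketone is too shielded to be attacked.

**Step 9**
Reactants: 17 6-{3-[2-(2,4-dimethoxy-6-propylbenzoyl)-3,5-dimethoxyphenyl]-2-oxopropyl}-2,2-dimethyl-4H-1,3-dioxin-4-one
Product: 19 6-{[2-(2,4-dimethoxy-6-propylbenzoyl)-3,5-dimethoxyphenyl]methyl}-4-hydroxy-2H-pyran-2-one, via acylketene 18 (not isolated)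
Conditions: toluene, 110 °C
Reagents that add atoms: none
Why: Thermal retro-[4+2] loss of acetone from the dioxinone gives acylketene 18, whose remote ketone adds through its enol oxygen to the ketene carbon and closes ring C as the 4-hydroxy-2-pyranone, the usual fate of 6-(2-oxoalkyl)dioxinones on heating.

**Step 10**
Reactants: 19 6-{[2-(2,4-dimethoxy-6-propylbenzoyl)-3,5-dimethoxyphenyl]methyl}-4-hydroxy-2H-pyran-2-one
Product: 20 6-{[2-(2,4-dihydroxy-6-propylbenzoyl)-3,5-dihydroxyphenyl]methyl}-4-hydroxy-2H-pyran-2-one
Conditions: BBr3 (excess), CH2Cl2, −78 °C → rt; then ice-water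
Reagents that add atoms: none
Why: In this Lewis-acid aryl methyl ether cleavage BBr3 binds each ether oxygen (the two ortho to the ketone first, helped by chelation) and bromide removes the methyl group, while the ketone, the propyl chain and the 4-hydroxy-2-pyranone are only complexed and should be released on hydrolysis.

**Compound list**
1 | 5-propylbenzene-1,3-diol | CCCc1cc(O)cc(O)c1 | starting material
2 | 1,3-dimethoxy-5-propylbenzene | CCCc1cc(OC)cc(OC)c1 | intermediate
3 | N-[(2,4-dimethoxy-6-propylphenyl)methylidene]-N-methylmethanaminium dichlorophosphate | CCCc1cc(OC)cc(OC)c1C=[N+](C)C.[O-]P(=O)(Cl)Cl | intermediate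
4 | 2,4-dimethoxy-6-propylbenzaldehyde | CCCc1cc(OC)cc(OC)c1C=O | intermediate
5 | 2,6-dimethyl-4H-pyran-4-one | Cc1cc(=O)cc(C)o1 | starting material
6 | lithium 2-methyl-6-methylidene-6H-pyran-4-olate | [Li+].C=C1C=C([O-])C=C(C)O1 | intermediate
7 | (±)-2-[2-(2,4-dimethoxy-6-propylphenyl)-2-hydroxyethyl]-6-methyl-4H-pyran-4-one (racemic) | CCCc1cc(OC)cc(OC)c1C(O)Cc1cc(=O)cc(C)o1 | intermediate
8 | 2-[2-(2,4-dimethoxy-6-propylphenyl)-2-oxoethyl]-6-methyl-4H-pyran-4-one | CCCc1cc(OC)cc(OC)c1C(=O)Cc1cc(=O)cc(C)o1 | intermediate
9 | 1-(2,4-dimethoxy-6-propylphenyl)octane-1,3,5,7-tetraone | CCCc1cc(OC)cc(OC)c1C(=O)CC(=O)CC(=O)CC(C)=O | intermediate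
10 | (2,4-dihydroxy-6-methylphenyl)(2,4-dimethoxy-6-propylphenyl)methanone | CCCc1cc(OC)cc(OC)c1C(=O)c1c(O)cc(O)cc1C | intermediate
11 | (2,4-dimethoxy-6-methylphenyl)(2,4-dimethoxy-6-propylphenyl)methanone | CCCc1cc(OC)cc(OC)c1C(=O)c1c(OC)cc(OC)cc1C | intermediate
12 | lithium (2,4-dimethoxy-6-methylidenecyclohexa-2,4-dien-1-ylidene)(2,4-dimethoxy-6-propylphenyl)methanolate | [Li+].CCCc1cc(OC)cc(OC)c1C([O-])=C1C(=C)C=C(OC)C=C1OC | intermediate
13 | [2-(2,4-dimethoxy-6-propylbenzoyl)-3,5-dimethoxyphenyl]acetic acid | CCCc1cc(OC)cc(OC)c1C(=O)c1c(OC)cc(OC)cc1CC(=O)O | intermediate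
14 | 2,2,6-trimethyl-4H-1,3-dioxin-4-one | CC1=CC(=O)OC(C)(C)O1 | starting material
15 | 2-[2-(2,4-dimethoxy-6-propylbenzoyl)-3,5-dimethoxyphenyl]-1-(1H-imidazol-1-yl)ethan-1-one | CCCc1cc(OC)cc(OC)c1C(=O)c1c(OC)cc(OC)cc1CC(=O)n1ccnc1 | intermediate
16 | lithium 2,2-dimethyl-6-methylidene-6H-1,3-dioxin-4-olate | [Li+].C=C1C=C([O-])OC(C)(C)O1 | intermediate
17 | 6-{3-[2-(2,4-dimethoxy-6-propylbenzoyl)-3,5-dimethoxyphenyl]-2-oxopropyl}-2,2-dimethyl-4H-1,3-dioxin-4-one | CCCc1cc(OC)cc(OC)c1C(=O)c1c(OC)cc(OC)cc1CC(=O)CC1=CC(=O)OC(C)(C)O1 | intermediate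
18 | 6-[2-(2,4-dimethoxy-6-propylbenzoyl)-3,5-dimethoxyphenyl]hex-1-ene-1,3,5-trione (acylketene) | CCCc1cc(OC)cc(OC)c1C(=O)c1c(OC)cc(OC)cc1CC(=O)CC(=O)C=C=O | intermediate
19 | 6-{[2-(2,4-dimethoxy-6-propylbenzoyl)-3,5-dimethoxyphenyl]methyl}-4-hydroxy-2H-pyran-2-one | CCCc1cc(OC)cc(OC)c1C(=O)c1c(OC)cc(OC)cc1Cc1cc(O)cc(=O)o1 | intermediate
20 | 6-{[2-(2,4-dihydroxy-6-propylbenzoyl)-3,5-dihydroxyphenyl]methyl}-4-hydroxy-2H-pyran-2-one | CCCc1cc(O)cc(O)c1C(=O)c1c(O)cc(O)cc1Cc1cc(O)cc(=O)o1 | target

**Total step count:** 10
**Longest linear sequence:** 10 steps (1 → 20); 5 and 14 are bought and enter directly.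

**Steps most likely to fail**

**Step 7.** Both aryl rings are twisted out of the carbonyl plane, which lowers the acidity of the C6' methyl group. Deprotonation may therefore stay incomplete, or stray to the propyl benzylic CH2 or to a ring C–H between two methoxy groups. The fallback brings the benzylic carbon and the carboxyl carbon in with a building block, so that no carbanion has to be made next to the crowded ketone.
- It sets out from 4. Pinnick oxidation (NaClO2, NaH2PO4, 2-methylbut-2-ene, t-BuOH/H2O) would give 2,4-dimethoxy-6-propylbenzoic acid F4.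
- Trifluoroacetic anhydride in CH2Cl2 would convert this into 2,4-dimethoxy-6-propylbenzoic trifluoroacetic anhydride F5.
- F5 would acylate commercial methyl (3,5-dimethoxyphenyl)acetate in a Friedel–Crafts reaction, ortho to the CH2CO2Me arm and para to a methoxy group. This would give methyl [2-(2,4-dimethoxy-6-propylbenzoyl)-3,5-dimethoxyphenyl]acetate F6.
- Saponification with LiOH in THF/H2O comes back to the route at 13.

**Step 5.** The open chain may fold the wrong way, break by retro-Claisen cleavage, or merely re-close to the pyranone on acidification. The fallback takes ring B from an aromatic building block instead of building it.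
- It sets out from 4. Commercial 1,3-dimethoxy-5-methylbenzene would be brominated with NBS in MeCN, para to one methoxy group, to give 2-bromo-1,5-dimethoxy-3-methylbenzene F1.
- Bromine–lithium exchange with n-BuLi in THF at −78 °C would give (2,4-dimethoxy-6-methylphenyl)lithium F2.
- Addition of F2 to 4 would give racemic (2,4-dimethoxy-6-methylphenyl)(2,4-dimethoxy-6-propylphenyl)methanol F3.
- Oxidation with MnO2 in CH2Cl2 comes back to the route at 11.

**Step 8.** Proton transfer from the doubly activated ArCH2C(=O) position of the imidazolide to the basic dienolate may outrun acylation, with ketene formation and self-condensation in its wake. The fallback forms the same C–C bond without any base.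
- It sets out from 13. Oxalyl chloride with catalytic DMF in CH2Cl2 would give [2-(2,4-dimethoxy-6-propylbenzoyl)-3,5-dimethoxyphenyl]acetyl chloride F7.
- Commercial 1-methoxy-1,3-bis(trimethylsilyloxy)buta-1,3-diene would be acylated by F7 at its terminal carbon in CH2Cl2 from −78 °C to rt. After aqueous work-up this would give methyl 6-[2-(2,4-dimethoxy-6-propylbenzoyl)-3,5-dimethoxyphenyl]-3,5-dioxohexanoate F8.
- DBU in toluene at reflux would lactonise the enol onto the ester and come back to the route at 19.

**Further compounds**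
F1 | step 5 | 2-bromo-1,5-dimethoxy-3-methylbenzene | Cc1cc(OC)cc(OC)c1Br
F2 | step 5 | (2,4-dimethoxy-6-methylphenyl)lithium | [Li]c1c(C)cc(OC)cc1OC
F3 | step 5 | (±)-(2,4-dimethoxy-6-methylphenyl)(2,4-dimethoxy-6-propylphenyl)methanol | CCCc1cc(OC)cc(OC)c1C(O)c1c(OC)cc(OC)cc1C
F4 | step 7 | 2,4-dimethoxy-6-propylbenzoic acid | CCCc1cc(OC)cc(OC)c1C(=O)O
F5 | step 7 | 2,4-dimethoxy-6-propylbenzoic trifluoroacetic anhydride | CCCc1cc(OC)cc(OC)c1C(=O)OC(=O)C(F)(F)F
F6 | step 7 | methyl [2-(2,4-dimethoxy-6-propylbenzoyl)-3,5-dimethoxyphenyl]acetate | CCCc1cc(OC)cc(OC)c1C(=O)c1c(OC)cc(OC)cc1CC(=O)OC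
F7 | step 8 | [2-(2,4-dimethoxy-6-propylbenzoyl)-3,5-dimethoxyphenyl]acetyl chloride | CCCc1cc(OC)cc(OC)c1C(=O)c1c(OC)cc(OC)cc1CC(=O)Cl
F8 | step 8 | methyl 6-[2-(2,4-dimethoxy-6-propylbenzoyl)-3,5-dimethoxyphenyl]-3,5-dioxohexanoate | CCCc1cc(OC)cc(OC)c1C(=O)c1c(OC)cc(OC)cc1CC(=O)CC(=O)CC(=O)OC
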